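(The readings are calculated with made-up constants; noise was put on by code.)

- maple: free monomer 0.010 M (fed, over 2.0 h); pre-initiator 80 µM; run made earlier; the fed solution adds 0.25 times the starting volume
- flask: free monomer 0.010 M (fed, over 2.0 h); pre-initiator 53 µM; time 10 d; the fed solution adds 0.25 times the starting volume

maple run (percent of the free monomer charged)

| time / d | monomer in chains / % | free monomer / % |
|---|---|---|
| 0.417 | 1 | 98 |
| 1.04 | 20 | 76 |
| 2.08 | 55 | 39 |
| 3.00 | 77 | 20 |

(scatter of a reading: 2 percentage points)

- amounts are per litre of the starting volume; all of the dose is in the solution fed
- the average divides the monomer in chains by the number of chains begun, living and dead together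
- the earlier runs do not show the number of chains; that part of a forecast is a guess
- no earlier run changes the charge of pre-initiator; that part of a forecast is a guess

- average number of monomer units in a chain (chains begun, living or dead) at 10 d
- part of the free monomer that has reacted at 10 d

**Uptake rate.** The flask holds less pre-initiator than the maple run. I follow one molecule of free monomer, which either stays free or enters a chain. The last two maple readings give a loss of 0.726 d⁻¹ and an apparent lag of 0.783 d. The feed ends in 2.0 h, sooner than that lag, so I drop it. I scale the loss by c(pre-initiator) and get 0.481 d⁻¹. This is the uptake rate, the chance per day that a free monomer molecule enters a chain, a pseudo-first-order rate constant.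

**Hand chain.** I keep the same lag for the flask. Then 1.19 % stays free at 10 d, so 98.8 % has reacted. If each pre-initiator starts one chain, the charge allows 189 units per chain at full uptake. The average is then 186.

**Weak link.** The scaling is a guess, since no earlier run changes that charge. A square-root scaling gives 0.591 d⁻¹ and leaves 0.431 % free. The reacted part therefore stays near 98.8 % either way. With fewer chains than pre-initiator, the same monomer in chains gives a higher average, so I hold 186 as my low end.

**The forecast.** The forecast gives 195 (165 to 280), above my average, and 98 % (90 % to 99.7 %), with its chain limit taken “if every pre-initiator starts a chain” and then leaning upward.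

**The result.** The flask gives an average of 216 and 99.4 % reacted.

    pre-initiator ⇌ initiator (K = 0.560, k = 2.40 × 10⁻⁵ s⁻¹)
    free monomer + living end → monomer in chains + living end, rate k2*[living end]*[free monomer] (k = 0.190 L mol⁻¹ s⁻¹)
    free monomer + initiator → living end + monomer in chains (k = 0.00380 L mol⁻¹ s⁻¹)

**Neighbour flask.** From 5.00 d to 10.0 d the flask's free monomer falls from 11.0 % to 0.551 %. That is an uptake rate of 0.600 d⁻¹, faster than my 0.481 d⁻¹. The neighbour is the same flask read at 4.0 d. My uptake rate and lag leave 21.3 % free there, and the neighbour holds 20 %. One chain per charged pre-initiator gives 152 units at its 80.3 % reacted, and the neighbour's average is 185.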